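**Strategy**

The target is read as a hidden dimer: the cyclopentenone ring (C1, C2, C3, C3a, C7a) and the carbons C8, C4, C5, C6, C7 of the cyclohexene are two copies of one 2-methoxycarbonyl-3-hexadecylcyclopentadienone. Everything rests on building that five-carbon unit from a (Z)-β-stannyl enone (C7a, C3a, C3) and methyl malonyl chloride (C1, C2): one Stille acylation/aldol operation makes C1–C7a and C2–C3, exploiting the 1,4-dicarbonyl relationship C1/C3 and the acidic β-keto ester C2. Dehydration, a catalytic asymmetric Diels–Alder dimerisation and retro-Claisen opening then give the bicycle; C4 and C7 are set by convex-face protonations.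

Key step: step 3

Remark: atoms are numbered as in 1H-indene (C8 = carboxyl carbon on C7). Whether the dimerisation in step 4 runs endo or exo does not change the final configuration, because C4 and C7 are both fixed by kinetic protonation (steps 4 and 5); compounds 10 and 11 are drawn for the endo course.

**Route**

Step 1
Reactants: 1 acetylene; 2 hexabutylditin
Product: 3 (Z)-1,2-bis(tributylstannyl)ethene
Conditions: Pd(PPh3)4 (2 mol%), acetylene (1 atm), 1,4-dioxane, 60 °C
Reagents that add atoms: none
Why: Pd(0)-catalysed bis-stannylation of an alkyne (oxidative addition of Sn–Sn, syn insertion, reductive elimination) can only place both tin groups on the same side, which fixes the Z geometry needed later for ring closure.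

Step 2
Reactants: 3 (Z)-1,2-bis(tributylstannyl)ethene; 4 heptadecanoyl chloride
Product: 5 (Z)-1-(tributylstannyl)nonadec-1-en-3-one
Conditions: 3 (1.2 equiv), PdCl2(PPh3)2 (2 mol%), CHCl3, 50 °C
Reagents that add atoms: none
Why: Stille acylation (Pd-catalysed ketone synthesis from an acid chloride and a vinylstannane) runs with retention of the Z geometry, and the acyl group installed first deactivates the remaining C–Sn bond so that mono-acylation is expected, the Z-β-stannyl enone being held by an O→Sn contact.

Step 3
Reactants: 5 (Z)-1-(tributylstannyl)nonadec-1-en-3-one; 6 methyl malonyl chloride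
Product: 8 racemic methyl 5-hexadecyl-5-hydroxy-2-oxocyclopent-3-ene-1-carboxylate, via Z-enedione 7 (not isolated)
Conditions: Pd2(dba)3 (2.5 mol%), P(2-furyl)3 (10 mol%), 1,2-dichloroethane, 50 °C; then Et3N (0.1 equiv), 0 °C
Reagents that add atoms: none
Why: Oxidative addition of the acyl chloride 6 to Pd(0), tin-to-palladium transfer of the vinyl group of 5 with retention and reductive elimination make the C1–C7a bond and give the Z-ene-1,4-dione 7 (Stille acylation). The β-keto ester methylene C2 of 7 then adds as its enol(ate) to the C3 ketone, which the Z double bond holds within reach, in an intramolecular aldol addition that closes the five-membered ring (C1, C2, C3, C3a, C7a) in the 5-exo-trig (enolexo) mode and makes the C2–C3 bond, which becomes the ring double bond on dehydration in step 4. The closest known reaction types are the Stille ketone synthesis and the base-mediated aldol cyclisation of cis-ene-1,4-diones to 4-hydroxycyclopent-2-enones, here run as one [3+2] operation. The two new stereocentres (C2 and the carbinol C3) are formed without control and need none, since both become sp2 in step 4. The step needs chemoselectivity for C2 attacking C3 rather than the chain methylene attacking C1, which the far higher acidity of the β-keto ester CH2 secures, and it needs the Z geometry, which the stereoretentive coupling delivers and which any E-7 can regain through reversible conjugate addition of the phosphine before it drains through the cyclisation.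

Step 4
Reactants: 8 racemic methyl 5-hexadecyl-5-hydroxy-2-oxocyclopent-3-ene-1-carboxylate (two molecules)
Product: 11 (3aR,4R,7S,7aS)-3,5-dihexadecyl-2,4-bis(methoxycarbonyl)-1-oxo-3a,4,7,7a-tetrahydro-1H-indene-7-carboxylic acid, via cyclopentadienone 9 (not isolated), via bridged endo dimer 10 (not isolated)
Conditions: [Cu(t-Bu-box)](SbF6)2 (20 mol%) in the antipode that leads to 11, CH2Cl2, slow addition of 8, 0 °C to 23 °C
Reagents that add atoms: none
Why: Proposed new method: the cationic Cu(II)–bis(oxazoline) Lewis acid should dehydrate 8 by E1cB to the cyclopentadienone 9 and bind 9 through its ketone and ester carbonyls (two-point binding), so that a free molecule of 9 adds as the diene to the unsubstituted C=C of the bound one on the ligand-exposed face in an endo Diels–Alder reaction that sets C3a and C7a (cis) and the bridgeheads, after which the water released opens the strained bridging β-keto ester ketone of 10 by retro-Claisen cleavage of C8–C4 and the ester enolate is protonated at C4 on the convex face (H4 cis to H3a); the closest known reaction types are the acid- or heat-induced dehydration/Diels–Alder dimerisation/retro-Claisen sequence of 4-hydroxycyclopentenones via cyclopentadienones and Cu(II)–box-catalysed Diels–Alder reactions of chelating β-keto ester dienophiles, and the ligand antipode that gives the (3aR,7aS) sense has to be fixed by experiment.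

Step 5
Reactants: 11 (3aR,4R,7S,7aS)-3,5-dihexadecyl-2,4-bis(methoxycarbonyl)-1-oxo-3a,4,7,7a-tetrahydro-1H-indene-7-carboxylic acid
Product: 14 (3aR,4R,7R,7aS)-3,5-dihexadecyl-2,4-bis(methoxycarbonyl)-1-oxo-3a,4,7,7a-tetrahydro-1H-indene-7-carboxylic acid, via acid chloride 12 (not isolated), via vinylketene 13 (not isolated)
Conditions: (COCl)2 (1.2 equiv), DMF (cat.), CH2Cl2, 0 °C, then evaporation; Et3N (1.5 equiv), THF, −78 °C; then H2O/THF, −78 °C to 0 °C
Reagents that add atoms: water, O
Why: Ketene-mediated α-epimerisation of a carboxylic acid: the acid chloride 12 loses HCl to the vinylketene 13 (C7 becomes sp2), and hydration gives an enediol that is protonated kinetically at C7 from the convex face, the face of H7a and away from the C7a–C1 bond, so that H7 ends cis to H7a and the carboxyl group cis to C1 (all-cis, 7R).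

**Compound list**

1 | acetylene | C#C | starting material
2 | hexabutylditin | CCCC[Sn](CCCC)(CCCC)[Sn](CCCC)(CCCC)CCCC | starting material
3 | (Z)-1,2-bis(tributylstannyl)ethene | CCCC[Sn](CCCC)(CCCC)/C=C\[Sn](CCCC)(CCCC)CCCC | intermediate
4 | heptadecanoyl chloride | CCCCCCCCCCCCCCCCC(=O)Cl | starting material
5 | (Z)-1-(tributylstannyl)nonadec-1-en-3-one | CCCCCCCCCCCCCCCCC(=O)/C=C\[Sn](CCCC)(CCCC)CCCC | intermediate
6 | methyl malonyl chloride (methyl 3-chloro-3-oxopropanoate) | COC(=O)CC(=O)Cl | starting material
7 | methyl (Z)-3,6-dioxodocos-4-enoate | CCCCCCCCCCCCCCCCC(=O)/C=C\C(=O)CC(=O)OC | intermediate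
8 | racemic methyl 5-hexadecyl-5-hydroxy-2-oxocyclopent-3-ene-1-carboxylate (C1 and C5 not controlled, both erased in step 4, hence no descriptors) | CCCCCCCCCCCCCCCCC1(O)C=CC(=O)C1C(=O)OC | intermediate
9 | methyl 2-hexadecyl-5-oxocyclopenta-1,3-diene-1-carboxylate | CCCCCCCCCCCCCCCCC1=C(C(=O)OC)C(=O)C=C1 | intermediate
10 | endo Diels–Alder dimer, dimethyl 3,5-dihexadecyl-1,8-dioxo-3a,4,7,7a-tetrahydro-1H-4,7-methanoindene-2,4-dicarboxylate (H3a and H7a syn to the C8 carbonyl bridge; enantiomer as in the SMILES) | CCCCCCCCCCCCCCCCC1=C[C@H]3[C@H]2C(=O)C(C(=O)OC)=C(CCCCCCCCCCCCCCCC)[C@H]2[C@]1(C(=O)OC)C3=O | intermediate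
11 | (3aR,4R,7S,7aS)-3,5-dihexadecyl-2,4-bis(methoxycarbonyl)-1-oxo-3a,4,7,7a-tetrahydro-1H-indene-7-carboxylic acid (7-epimer of the target) | CCCCCCCCCCCCCCCCC1=C[C@H](C(=O)O)[C@H]2C(=O)C(C(=O)OC)=C(CCCCCCCCCCCCCCCC)[C@H]2[C@H]1C(=O)OC | intermediate
12 | dimethyl (3aR,4R,7S,7aS)-7-(chlorocarbonyl)-3,5-dihexadecyl-1-oxo-3a,4,7,7a-tetrahydro-1H-indene-2,4-dicarboxylate | CCCCCCCCCCCCCCCCC1=C[C@H](C(=O)Cl)[C@H]2C(=O)C(C(=O)OC)=C(CCCCCCCCCCCCCCCC)[C@H]2[C@H]1C(=O)OC | intermediate
13 | dimethyl (3aR,4R,7aS)-3,5-dihexadecyl-1-oxo-7-(oxomethylidene)-3a,4,7,7a-tetrahydro-1H-indene-2,4-dicarboxylate (vinylketene) | CCCCCCCCCCCCCCCCC1=CC(=C=O)[C@H]2C(=O)C(C(=O)OC)=C(CCCCCCCCCCCCCCCC)[C@H]2[C@H]1C(=O)OC | intermediate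
14 | (3aR,4R,7R,7aS)-3,5-dihexadecyl-2,4-bis(methoxycarbonyl)-1-oxo-3a,4,7,7a-tetrahydro-1H-indene-7-carboxylic acid | CCCCCCCCCCCCCCCCC1=C[C@@H](C(=O)O)[C@H]2C(=O)C(C(=O)OC)=C(CCCCCCCCCCCCCCCC)[C@H]2[C@H]1C(=O)OC | target

**Count and risks**

Total step count: 5. Longest linear sequence: 5 steps (1 → 2 → 3 → 4 → 5).

Steps most likely to fail:

1. Step 4 (Proposed new method). The uncatalysed dimerisation of 9 may outrun the copper-bound pathway, which would erode the enantiomeric purity; the dimerisation may also take the wrong orientation. Fallback with known chemistry, setting out from 8: the same dehydration/Diels–Alder dimerisation/retro-Claisen cascade is run without chiral control (CF3CO2H cat., CH2Cl2, 23 °C). It should give the racemate, that is 11 together with the enantiomeric bridged dimer F1 (not isolated) and the enantiomeric acid F2. The racemate is resolved by crystallising the 1-phenylethylammonium salt of 11 F3 (the amine antipode is chosen by trial; preparative chiral SFC is the alternative), and dilute HCl liberates the acid, which comes back to the route at 11.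

2. Step 3 (key step). Transmetalation of the acyl-deactivated vinylstannane may be slow, 5 or 7 may isomerise from Z to E, and 6 may self-condense. Fallback, setting out from 5: iododestannylation (I2, CH2Cl2, 0 °C) with retention should give (Z)-1-iodononadec-1-en-3-one F4. A Pd-catalysed carbonylative coupling with potassium methyl malonate follows (Pd(OAc)2/Xantphos, CO 1 atm, MgCl2, Et3N, THF, 60 °C): the acyl-palladium species formed from F4 and CO acylates the magnesium malonate, decarboxylation gives 7, and 7 cyclises as before. The bonds C1–C7a and C2–C3 are again made in one operation, and the route is rejoined at 8.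

3. Step 5. The enediol may be protonated at C5 instead of C7 (giving the conjugated acid), the facial selectivity may be poor, or the ketene may dimerise. Fallback, setting out from 11: the C1 ketone is dehydrogenated towards C7a–C7 with IBX (DMSO/fluorobenzene, 65 °C) to the 7,7a-didehydro acid F5, a 4-oxo-2-enoic acid. Its ene-1,4-dicarbonyl unit is then reduced with zinc in acetic acid (0 °C); both new hydrogens (H7a and H7) are delivered by protonation on the convex face, cis to H3a, which should give 14 directly.

**Further compounds**

F1 | step 4 | enantiomer of the bridged endo dimer 10 (not isolated) | CCCCCCCCCCCCCCCCC1=C[C@@H]3[C@@H]2C(=O)C(C(=O)OC)=C(CCCCCCCCCCCCCCCC)[C@@H]2[C@@]1(C(=O)OC)C3=O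
F2 | step 4 | (3aS,4S,7R,7aR)-3,5-dihexadecyl-2,4-bis(methoxycarbonyl)-1-oxo-3a,4,7,7a-tetrahydro-1H-indene-7-carboxylic acid (enantiomer of 11) | CCCCCCCCCCCCCCCCC1=C[C@@H](C(=O)O)[C@@H]2C(=O)C(C(=O)OC)=C(CCCCCCCCCCCCCCCC)[C@@H]2[C@@H]1C(=O)OC
F3 | step 4 | 1-phenylethylammonium salt of 11 (one enantiomer of the amine, drawn without its configuration) | CCCCCCCCCCCCCCCCC1=C[C@H](C(=O)[O-])[C@H]2C(=O)C(C(=O)OC)=C(CCCCCCCCCCCCCCCC)[C@H]2[C@H]1C(=O)OC.CC([NH3+])c1ccccc1
F4 | step 3 | (Z)-1-iodononadec-1-en-3-one | CCCCCCCCCCCCCCCCC(=O)/C=C\I
F5 | step 5 | 7,7a-didehydro acid, 3,5-dihexadecyl-2,4-bis(methoxycarbonyl)-1-oxo-3a,4-dihydro-1H-indene-7-carboxylic acid (C3a and C4 as in 11) | CCCCCCCCCCCCCCCCC1=CC(C(=O)O)=C2C(=O)C(C(=O)OC)=C(CCCCCCCCCCCCCCCC)[C@H]2[C@H]1C(=O)OC
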